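**Retrosynthetic overview**
1. The last C–C bond is a C(sp3)–C(sp2) Negishi union of an alkylzinc (carvone-derived stereocentre plus complete left arm, acid masked as a 2-(trimethylsilyl)ethyl ester) with an α-iodo enoate that carries the butenolide; fluoride then frees the acid.
2. The α-iodo enoate comes from a methyl ynoate by syn-hydrostannation and iodination, which fixes the right-hand Z-enoate; the ynoate comes from a terminal alkyne by base-free oxidative methoxycarbonylation.
3. The plan rests on the only ring, a furan-2(5H)-one with the chain on C4, H on C3 and an unsubstituted C5H2 bound to O1: O1–C5–C4–C3 is propargyl alcohol, C2 is CO2, and the C4–CH2 bond comes from a homopropargyl Grignard carbon, all in one flask.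
4. Core: (S)-carvone loses its methyl-bearing ring carbon (epoxidation, hydrolysis, periodate) and is reduced to (4S)-4-isopropenyl-δ-valerolactone; its arms are grown by Grignard addition and Johnson–Claisen rearrangement (E-alkene) and a Z-selective diaryl-phosphonate olefination.
5. Ring order: the butenolide is closed first (step 2) and carried to the end; the six-membered lactone and lactol of the core are temporary and are opened in step 14.

Key step: step 2

Remark: (S)-carvone is mapped so that its CH2–C(=O) arm becomes the allylic arm and its CH2–CH= arm the ethylene arm of the stereocentre; with this mapping the untouched carvone centre is the (S) centre of the target.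

**Route**

Step 1
Reactants: 1 (4-bromobut-1-yn-1-yl)trimethylsilane
Product: 2 [4-(trimethylsilyl)but-3-yn-1-yl]magnesium bromide
Conditions: Mg turnings, I2 (cat.), THF, 25–40 °C
Reagents that add atoms: magnesium [Mg]
Why: Grignard formation by magnesium insertion into a primary C–Br bond is routine, and the silyl cap removes the acidic alkyne C–H that would otherwise quench the reagent.

Step 2
Reactants: 2 [4-(trimethylsilyl)but-3-yn-1-yl]magnesium bromide; 3 propargyl alcohol; 4 carbon dioxide
Product: 9 4-[4-(trimethylsilyl)but-3-yn-1-yl]furan-2(5H)-one, via chloromagnesium prop-2-yn-1-olate 5 (not isolated), via cyclic alkenylmagnesium alkoxide 6 (not isolated), via magnesium alkoxide carboxylate 7 (not isolated), via Z-hydroxy acid 8 (not isolated)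
Conditions: 3, i-PrMgCl (1.0 equiv), THF, −20 °C; then 2 (1.4 equiv), CuI (10 mol%), THF/Et2O, 0 °C→rt; CO2 (1 atm), −20 °C→rt; 2 M HCl, rt
Reagents that add atoms: none
Why: Alkoxide 5 binds the copper-activated alkylmagnesium species formed from 2 and CuI, which transfers its alkyl group to the internal alkyne carbon while magnesium ends on the terminal carbon anti to it, closing the five-membered oxamagnesole 6; this is the known copper-catalysed anti-carbomagnesiation of prop-2-yn-1-ol by Grignard reagents. The alkenyl–Mg bond of 6 is carboxylated by CO2 with retention, so the carboxylate in 7 sits cis to CH2O. On acidification hydroxy acid 8 lactonises by 5-exo-trig acyl substitution, which closes the furanone (O1–C2) with the chain on C4, H on C3 and CH2–O at C5. No stereocentre is formed; the step needs regio- and anti-selectivity in the carbometalation, and both are imposed by the alkoxide chelate, since a syn or regio-reversed adduct could not close to this butenolide. The silyl-capped alkyne of 2 has neither a directing group nor an acidic C–H and stays a spectator, and pre-forming 5 with i-PrMgCl spares the functionalised Grignard reagent.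

Step 3
Reactants: 9 4-[4-(trimethylsilyl)but-3-yn-1-yl]furan-2(5H)-one
Product: 10 4-(but-3-yn-1-yl)furan-2(5H)-one
Conditions: Bu4NF, AcOH, THF, 0 °C
Reagents that add atoms: none
Why: Fluoride-induced protodesilylation of the C(sp)–Si bond is fast even when buffered with acetic acid, and the buffer protects the base-sensitive butenolide from γ-deprotonation or ring opening.

Step 4
Reactants: 10 4-(but-3-yn-1-yl)furan-2(5H)-one
Product: 11 methyl 5-(5-oxo-2,5-dihydrofuran-3-yl)pent-2-ynoate
Conditions: PdCl2 (5 mol%), CuCl2 (2.2 equiv), NaOAc (2.2 equiv), CO (1 atm), MeOH, rt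
Reagents that add atoms: carbon monoxide [C-]#[O+]; methanol CO
Why: Palladium-catalysed oxidative alkoxycarbonylation of a terminal alkyne (alkynylpalladium formation, CO insertion, methanolysis, reoxidation of zerovalent palladium by CuCl2) installs the ester without the strong base that the butenolide would not survive.

Step 5
Reactants: 11 methyl 5-(5-oxo-2,5-dihydrofuran-3-yl)pent-2-ynoate
Product: 12 methyl (2E)-5-(5-oxo-2,5-dihydrofuran-3-yl)-2-(tributylstannyl)pent-2-enoate
Conditions: Bu3SnH (1.05 equiv), Pd(PPh3)4 (3 mol%), THF, 0 °C→rt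
Reagents that add atoms: tributyltin hydride CCCC[SnH](CCCC)CCCC
Why: Palladium-catalysed hydrostannation adds H and Sn syn across the ynoate with tin on the ester-bearing carbon, so the ester ends cis to the chain, while the β,β-disubstituted butenolide alkene is far less reactive.

Step 6
Reactants: 12 methyl (2E)-5-(5-oxo-2,5-dihydrofuran-3-yl)-2-(tributylstannyl)pent-2-enoate
Product: 13 methyl (2E)-2-iodo-5-(5-oxo-2,5-dihydrofuran-3-yl)pent-2-enoate
Conditions: I2, CH2Cl2, 0 °C
Reagents that add atoms: iodine II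
Why: Iododestannylation is an ipso electrophilic substitution at the C–Sn bond that proceeds with retention, so the ester stays cis to the butenolide-bearing chain.

Step 7
Reactants: 14 2-(trimethylsilyl)ethanol; 15 bromoacetyl bromide
Product: 16 2-(trimethylsilyl)ethyl bromoacetate
Conditions: pyridine, CH2Cl2, 0 °C
Reagents that add atoms: none
Why: O-acylation of a primary alcohol by an acyl bromide (esterification) is much faster than displacement of the α-bromide.

Step 8
Reactants: 16 2-(trimethylsilyl)ethyl bromoacetate; 17 diphenyl phosphite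
Product: 18 2-(trimethylsilyl)ethyl 2-(diphenoxyphosphoryl)acetate
Conditions: Et3N, CH2Cl2, 0 °C→rt
Reagents that add atoms: none
Why: Michaelis–Becker-type P-alkylation, in which the amine-generated phosphite anion displaces the activated α-bromide, is the standard entry to diaryl phosphonoacetates.

Step 9
Reactants: 18 2-(trimethylsilyl)ethyl 2-(diphenoxyphosphoryl)acetate; 19 5-bromo-2-methylpent-2-ene
Product: 20 2-(trimethylsilyl)ethyl 2-(diphenoxyphosphoryl)-6-methylhept-5-enoate (racemic)
Conditions: NaH (1.0 equiv), Bu4NI (cat.), DMSO/THF, 0 °C→rt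
Reagents that add atoms: none
Why: The doubly stabilised phosphonoacetate anion undergoes SN2 C-alkylation by the unhindered primary bromide, and one equivalent of base limits dialkylation.

Step 10
Reactants: 21 (S)-(+)-carvone
Product: 22 (1S,4S,6S)-1-methyl-4-(prop-1-en-2-yl)-7-oxabicyclo[4.1.0]heptan-2-one
Conditions: 30% aq. H2O2, NaOH (cat.), MeOH, 0 °C
Reagents that add atoms: hydrogen peroxide OO
Why: Weitz–Scheffer nucleophilic epoxidation attacks only the electron-poor enone alkene, anti to the C4 substituent, and leaves the isopropenyl group alone; both new stereocentres are excised in the next step.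

Step 11
Reactants: 22 (1S,4S,6S)-1-methyl-4-(prop-1-en-2-yl)-7-oxabicyclo[4.1.0]heptan-2-one
Product: 24 (3S)-5-oxo-3-(prop-1-en-2-yl)pentanoic acid, via ketodiol 23 (not isolated)
Conditions: 1 M aq. H2SO4, THF, rt; then NaIO4 (2.5 equiv), 0 °C→rt
Reagents that add atoms: water O; sodium periodate [Na+].[O-]I(=O)(=O)=O
Why: Acid-catalysed hydrolysis opens the epoxy ketone to ketodiol 23, and periodate (Malaprade cleavage) then cuts both C–C bonds flanking the methyl-bearing carbon, which leaves as acetic acid, giving an aldehyde on one arm and an acid on the other without touching the stereocentre.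

Step 12
Reactants: 24 (3S)-5-oxo-3-(prop-1-en-2-yl)pentanoic acid
Product: 26 (4S)-4-(prop-1-en-2-yl)tetrahydro-2H-pyran-2-one, via hydroxy acid 25 (not isolated)
Conditions: NaBH4, EtOH/H2O, 0 °C; then 2 M HCl to pH 1, rt
Reagents that add atoms: none
Why: Borohydride reduces only the aldehyde, and the 5-hydroxy acid 25 closes to the δ-lactone on acidification (6-exo-trig lactonisation), which fixes one arm as an acyl carbon and the other as an alkoxy carbon.

Step 13
Reactants: 26 (4S)-4-(prop-1-en-2-yl)tetrahydro-2H-pyran-2-one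
Product: 27 (4S)-4-(prop-1-en-2-yl)tetrahydro-2H-pyran-2-ol (anomer mixture)
Conditions: i-Bu2AlH (1.1 equiv), CH2Cl2, −78 °C; aq. potassium sodium tartrate (KNaC4H4O6)
Reagents that add atoms: none
Why: At −78 °C the aluminium hemiacetal formed by one hydride addition is stable and gives the lactol on work-up (partial lactone reduction).

Step 14
Reactants: 27 (4S)-4-(prop-1-en-2-yl)tetrahydro-2H-pyran-2-ol; 28 isopropenylmagnesium bromide
Product: 29 (3S)-6-methyl-3-(prop-1-en-2-yl)hept-6-ene-1,5-diol (mixture of C5 epimers)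
Conditions: 28 (3 equiv), THF, 0 °C→rt; aq. NH4Cl
Reagents that add atoms: none
Why: The lactol reacts through its open hydroxy-aldehyde form, so excess alkenyl Grignard reagent adds to the aldehyde carbon (1,2-addition) to give the 2-methylallylic alcohol needed for the Claisen step; the carbinol configuration is irrelevant because that carbon becomes sp2.

Step 15
Reactants: 29 (3S)-6-methyl-3-(prop-1-en-2-yl)hept-6-ene-1,5-diol
Product: 30 (5S)-7-[(tert-butyldimethylsilyl)oxy]-2-methyl-5-(prop-1-en-2-yl)hept-1-en-3-ol (mixture of C3 epimers)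
Conditions: TBSCl (1.05 equiv), imidazole, CH2Cl2, −20→0 °C
Reagents that add atoms: tert-butyldimethylsilyl chloride CC(C)(C)[Si](C)(C)Cl
Why: Silylation with one equivalent of TBSCl at low temperature selects the unhindered primary hydroxyl over the secondary allylic one.

Step 16
Reactants: 30 (5S)-7-[(tert-butyldimethylsilyl)oxy]-2-methyl-5-(prop-1-en-2-yl)hept-1-en-3-ol; 31 triethyl orthoacetate
Product: 33 ethyl (4E,7R)-9-[(tert-butyldimethylsilyl)oxy]-4-methyl-7-(prop-1-en-2-yl)non-4-enoate, via ketene acetal 32 (not isolated)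
Conditions: EtCO2H (cat.), 31 (neat, excess), 140 °C, EtOH distilled off
Reagents that add atoms: none
Why: Johnson–Claisen rearrangement: orthoester exchange and loss of ethanol give ketene acetal 32, whose chair [3,3]-sigmatropic shift places the carbinol substituent equatorial and so should deliver the E-trisubstituted alkene with the two-carbon ester extension.

Step 17
Reactants: 33 ethyl (4E,7R)-9-[(tert-butyldimethylsilyl)oxy]-4-methyl-7-(prop-1-en-2-yl)non-4-enoate
Product: 34 (4E,7R)-9-[(tert-butyldimethylsilyl)oxy]-4-methyl-7-(prop-1-en-2-yl)non-4-enal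
Conditions: i-Bu2AlH (1.05 equiv), CH2Cl2, −78 °C; aq. KNaC4H4O6
Reagents that add atoms: none
Why: At −78 °C i-Bu2AlH adds once to the ethyl ester and the tetrahedral intermediate persists until work-up, when it releases the aldehyde (partial ester reduction).

Step 18
Reactants: 34 (4E,7R)-9-[(tert-butyldimethylsilyl)oxy]-4-methyl-7-(prop-1-en-2-yl)non-4-enal; 20 2-(trimethylsilyl)ethyl 2-(diphenoxyphosphoryl)-6-methylhept-5-enoate
Product: 35 2-(trimethylsilyl)ethyl (2Z,6E,9R)-11-[(tert-butyldimethylsilyl)oxy]-6-methyl-2-(4-methylpent-3-en-1-yl)-9-(prop-1-en-2-yl)undeca-2,6-dienoate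
Conditions: NaH, THF, −78→0 °C
Reagents that add atoms: none
Why: Horner–Wadsworth–Emmons olefination with a diaryl phosphonate (Ando modification): the electron-poor diphenoxyphosphoryl group makes collapse of the kinetic adduct fast, which should favour the Z-enoate with the ester cis to the aldehyde-derived chain.

Step 19
Reactants: 35 2-(trimethylsilyl)ethyl (2Z,6E,9R)-11-[(tert-butyldimethylsilyl)oxy]-6-methyl-2-(4-methylpent-3-en-1-yl)-9-(prop-1-en-2-yl)undeca-2,6-dienoate
Product: 36 2-(trimethylsilyl)ethyl (2Z,6E,9R)-11-hydroxy-6-methyl-2-(4-methylpent-3-en-1-yl)-9-(prop-1-en-2-yl)undeca-2,6-dienoate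
Conditions: camphorsulfonic acid (cat.), MeOH/CH2Cl2, 0 °C
Reagents that add atoms: none
Why: Acid-catalysed methanolysis removes the primary TBS ether under conditions that leave the fluoride-labile 2-(trimethylsilyl)ethyl ester and the alkenes untouched.

Step 20
Reactants: 36 2-(trimethylsilyl)ethyl (2Z,6E,9R)-11-hydroxy-6-methyl-2-(4-methylpent-3-en-1-yl)-9-(prop-1-en-2-yl)undeca-2,6-dienoate
Product: 37 2-(trimethylsilyl)ethyl (2Z,6E,9R)-11-iodo-6-methyl-2-(4-methylpent-3-en-1-yl)-9-(prop-1-en-2-yl)undeca-2,6-dienoate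
Conditions: I2, PPh3, imidazole, CH2Cl2, 0 °C→rt
Reagents that add atoms: iodine II
Why: Appel-type iodination converts the primary alcohol to the iodide by SN2 displacement of the alkoxyphosphonium ion under neutral conditions that the polyene tolerates.

Step 21
Reactants: 37 2-(trimethylsilyl)ethyl (2Z,6E,9R)-11-iodo-6-methyl-2-(4-methylpent-3-en-1-yl)-9-(prop-1-en-2-yl)undeca-2,6-dienoate; 13 methyl (2E)-2-iodo-5-(5-oxo-2,5-dihydrofuran-3-yl)pent-2-enoate
Product: 39 2-(trimethylsilyl)ethyl (2Z,6E,9S,12Z)-12-(methoxycarbonyl)-6-methyl-2-(4-methylpent-3-en-1-yl)-15-(5-oxo-2,5-dihydrofuran-3-yl)-9-(prop-1-en-2-yl)pentadeca-2,6,12-trienoate, via alkylzinc iodide 38 (not isolated)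
Conditions: Zn dust (BrCH2CH2Br, TMSCl activation), DMA, 40 °C; then 13, PdCl2(dppf) (5 mol%), THF/DMA, rt→40 °C
Reagents that add atoms: none
Why: Zinc inserts into the primary C–I bond to give the ester-tolerant alkylzinc 38, and Negishi coupling (oxidative addition of zerovalent palladium to the alkenyl iodide, transmetalation, reductive elimination) joins C(sp3) to C(sp2) with retention of alkene geometry, the wide-bite-angle dppf ligand disfavouring β-hydride elimination.

Step 22
Reactants: 39 2-(trimethylsilyl)ethyl (2Z,6E,9S,12Z)-12-(methoxycarbonyl)-6-methyl-2-(4-methylpent-3-en-1-yl)-15-(5-oxo-2,5-dihydrofuran-3-yl)-9-(prop-1-en-2-yl)pentadeca-2,6,12-trienoate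
Product: 40 (2Z,6E,9S,12Z)-12-(methoxycarbonyl)-6-methyl-2-(4-methylpent-3-en-1-yl)-15-(5-oxo-2,5-dihydrofuran-3-yl)-9-(prop-1-en-2-yl)pentadeca-2,6,12-trienoic acid (CNP0162600.1)
Conditions: Bu4NF, THF, 0 °C→rt; cold 0.5 M HCl work-up
Reagents that add atoms: none
Why: Fluoride attacks silicon and triggers β-elimination of ethene and fluorotrimethylsilane to release the carboxylate, conditions under which the methyl ester and the lactone should not be cleaved and the remote stereocentre is untouched.

**Compound list**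
1 | (4-bromobut-1-yn-1-yl)trimethylsilane | C[Si](C)(C)C#CCCBr | starting material
2 | [4-(trimethylsilyl)but-3-yn-1-yl]magnesium bromide | C[Si](C)(C)C#CCC[Mg]Br | intermediate
3 | propargyl alcohol (prop-2-yn-1-ol) | C#CCO | starting material
4 | carbon dioxide | O=C=O | starting material
5 | chloromagnesium prop-2-yn-1-olate | C#CCO[Mg]Cl | intermediate
6 | 4-[4-(trimethylsilyl)but-3-yn-1-yl]-2,5-dihydro-1,2-oxamagnesole (cyclic alkenylmagnesium alkoxide, Mg on the former terminal alkyne carbon) | C[Si](C)(C)C#CCCC1=C[Mg]OC1 | intermediate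
7 | magnesium (2Z)-3-(oxidomethyl)-7-(trimethylsilyl)hept-2-en-6-ynoate | [Mg+2].[O-]C/C(CCC#C[Si](C)(C)C)=C\C([O-])=O | intermediate
8 | (2Z)-3-(hydroxymethyl)-7-(trimethylsilyl)hept-2-en-6-ynoic acid | OC/C(CCC#C[Si](C)(C)C)=C\C(O)=O | intermediate
9 | 4-[4-(trimethylsilyl)but-3-yn-1-yl]furan-2(5H)-one | C[Si](C)(C)C#CCCC1=CC(=O)OC1 | intermediate
10 | 4-(but-3-yn-1-yl)furan-2(5H)-one | C#CCCC1=CC(=O)OC1 | intermediate
11 | methyl 5-(5-oxo-2,5-dihydrofuran-3-yl)pent-2-ynoate | COC(=O)C#CCCC1=CC(=O)OC1 | intermediate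
12 | methyl (2E)-5-(5-oxo-2,5-dihydrofuran-3-yl)-2-(tributylstannyl)pent-2-enoate (ester cis to chain) | COC(=O)/C(=C\CCC1=CC(=O)OC1)[Sn](CCCC)(CCCC)CCCC | intermediate
13 | methyl (2E)-2-iodo-5-(5-oxo-2,5-dihydrofuran-3-yl)pent-2-enoate (ester cis to chain) | COC(=O)/C(I)=C\CCC1=CC(=O)OC1 | intermediate
14 | 2-(trimethylsilyl)ethanol | C[Si](C)(C)CCO | starting material
15 | bromoacetyl bromide | BrCC(Br)=O | starting material
16 | 2-(trimethylsilyl)ethyl bromoacetate | C[Si](C)(C)CCOC(=O)CBr | intermediate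
17 | diphenyl phosphite | O=[PH](Oc1ccccc1)Oc1ccccc1 | starting material
18 | 2-(trimethylsilyl)ethyl 2-(diphenoxyphosphoryl)acetate | C[Si](C)(C)CCOC(=O)CP(=O)(Oc1ccccc1)Oc1ccccc1 | intermediate
19 | 5-bromo-2-methylpent-2-ene | CC(C)=CCCBr | starting material
20 | 2-(trimethylsilyl)ethyl 2-(diphenoxyphosphoryl)-6-methylhept-5-enoate (racemic) | CC(C)=CCCC(C(=O)OCC[Si](C)(C)C)P(=O)(Oc1ccccc1)Oc1ccccc1 | intermediate
21 | (S)-(+)-carvone | CC1=CC[C@H](C(C)=C)CC1=O | starting material
22 | (1S,4S,6S)-1-methyl-4-(prop-1-en-2-yl)-7-oxabicyclo[4.1.0]heptan-2-one (epoxide trans to isopropenyl) | C[C@]12O[C@H]1C[C@H](C(C)=C)CC2=O | intermediate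
23 | (2S,3R,5S)-2,3-dihydroxy-2-methyl-5-(prop-1-en-2-yl)cyclohexan-1-one (trans-diol; its configuration is immaterial) | C[C@]1(O)[C@H](O)C[C@H](C(C)=C)CC1=O | intermediate
24 | (3S)-5-oxo-3-(prop-1-en-2-yl)pentanoic acid | O=CC[C@H](C(C)=C)CC(=O)O | intermediate
25 | (3S)-5-hydroxy-3-(prop-1-en-2-yl)pentanoic acid | OCC[C@H](C(C)=C)CC(=O)O | intermediate
26 | (4S)-4-(prop-1-en-2-yl)tetrahydro-2H-pyran-2-one | O=C1C[C@@H](C(C)=C)CCO1 | intermediate
27 | (4S)-4-(prop-1-en-2-yl)tetrahydro-2H-pyran-2-ol (anomer mixture) | OC1C[C@@H](C(C)=C)CCO1 | intermediate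
28 | isopropenylmagnesium bromide (prop-1-en-2-ylmagnesium bromide) | C=C(C)[Mg]Br | starting material
29 | (3S)-6-methyl-3-(prop-1-en-2-yl)hept-6-ene-1,5-diol (C5 epimers) | C=C(C)C(O)C[C@@H](C(C)=C)CCO | intermediate
30 | (5S)-7-[(tert-butyldimethylsilyl)oxy]-2-methyl-5-(prop-1-en-2-yl)hept-1-en-3-ol (C3 epimers) | C=C(C)C(O)C[C@@H](C(C)=C)CCO[Si](C)(C)C(C)(C)C | intermediate
31 | triethyl orthoacetate | CC(OCC)(OCC)OCC | starting material
32 | tert-butyl{[(3S)-5-[(1-ethoxyethenyl)oxy]-6-methyl-3-(prop-1-en-2-yl)hept-6-en-1-yl]oxy}dimethylsilane (ketene acetal, C5 epimers) | C=C(C)C(OC(=C)OCC)C[C@@H](C(C)=C)CCO[Si](C)(C)C(C)(C)C | intermediate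
33 | ethyl (4E,7R)-9-[(tert-butyldimethylsilyl)oxy]-4-methyl-7-(prop-1-en-2-yl)non-4-enoate | CCOC(=O)CC/C(C)=C/C[C@@H](C(C)=C)CCO[Si](C)(C)C(C)(C)C | intermediate
34 | (4E,7R)-9-[(tert-butyldimethylsilyl)oxy]-4-methyl-7-(prop-1-en-2-yl)non-4-enal | O=CCC/C(C)=C/C[C@@H](C(C)=C)CCO[Si](C)(C)C(C)(C)C | intermediate
35 | 2-(trimethylsilyl)ethyl (2Z,6E,9R)-11-[(tert-butyldimethylsilyl)oxy]-6-methyl-2-(4-methylpent-3-en-1-yl)-9-(prop-1-en-2-yl)undeca-2,6-dienoate | CC(C)=CCC/C(C(=O)OCC[Si](C)(C)C)=C/CC/C(C)=C/C[C@@H](C(C)=C)CCO[Si](C)(C)C(C)(C)C | intermediate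
36 | 2-(trimethylsilyl)ethyl (2Z,6E,9R)-11-hydroxy-6-methyl-2-(4-methylpent-3-en-1-yl)-9-(prop-1-en-2-yl)undeca-2,6-dienoate | CC(C)=CCC/C(C(=O)OCC[Si](C)(C)C)=C/CC/C(C)=C/C[C@@H](C(C)=C)CCO | intermediate
37 | 2-(trimethylsilyl)ethyl (2Z,6E,9R)-11-iodo-6-methyl-2-(4-methylpent-3-en-1-yl)-9-(prop-1-en-2-yl)undeca-2,6-dienoate | CC(C)=CCC/C(C(=O)OCC[Si](C)(C)C)=C/CC/C(C)=C/C[C@@H](C(C)=C)CCI | intermediate
38 | alkylzinc iodide from 37 (C11–ZnI, 9R) | CC(C)=CCC/C(C(=O)OCC[Si](C)(C)C)=C/CC/C(C)=C/C[C@@H](C(C)=C)CC[Zn]I | intermediate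
39 | 2-(trimethylsilyl)ethyl (2Z,6E,9S,12Z)-12-(methoxycarbonyl)-6-methyl-2-(4-methylpent-3-en-1-yl)-15-(5-oxo-2,5-dihydrofuran-3-yl)-9-(prop-1-en-2-yl)pentadeca-2,6,12-trienoate | C=C(C)[C@H](C/C=C(\C)CC/C=C(/CCC=C(C)C)C(=O)OCC[Si](C)(C)C)CC/C(=C/CCC1=CC(=O)OC1)C(=O)OC | intermediate
40 | (2Z,6E,9S,12Z)-12-(methoxycarbonyl)-6-methyl-2-(4-methylpent-3-en-1-yl)-15-(5-oxo-2,5-dihydrofuran-3-yl)-9-(prop-1-en-2-yl)pentadeca-2,6,12-trienoic acid (CNP0162600.1) | C=C(C)[C@H](C/C=C(\C)CC/C=C(/CCC=C(C)C)C(=O)O)CC/C(=C/CCC1=CC(=O)OC1)C(=O)OC | target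

**Step count**
Total: 22 steps. Longest linear sequence: 13 steps (steps 10–22, from (S)-carvone 21 to 40).

**Steps most likely to fail, with fallbacks**

Step 2. The carbomagnesiation may stall or go astray through deprotonation of the terminal alkyne C–H, homocoupling of the functionalised Grignard reagent, or incomplete carboxylation and lactonisation. The fallback builds the same C4–CH2 bond on a purchased ring. It sets out from bromide 1: zinc insertion (Zn dust, I2 cat., DMA, 80 °C) should give [4-(trimethylsilyl)but-3-yn-1-yl]zinc bromide F1, and Negishi coupling of this reagent with commercial 4-bromofuran-2(5H)-one (O=C1C=C(Br)CO1; PdCl2(dppf), THF/DMA, rt) rejoins the route at 9.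

Step 18. Z-selectivity may erode because the phosphonate is α-branched and the aldehyde unbranched, giving E/Z mixtures that are hard to separate. The fallback sets the geometry by syn-hydrometalation instead of olefination and sets out from aldehyde 34. Ohira–Bestmann homologation (dimethyl (1-diazo-2-oxopropyl)phosphonate, K2CO3, MeOH) gives tert-butyl(dimethyl){[(3R,5E)-6-methyl-3-(prop-1-en-2-yl)dec-5-en-9-yn-1-yl]oxy}silane F2. Lithiation (n-BuLi, THF, −78 °C) and CO2 give (6E,9R)-11-[(tert-butyldimethylsilyl)oxy]-6-methyl-9-(prop-1-en-2-yl)undec-6-en-2-ynoic acid F3, which is esterified with 14 (dicyclohexylcarbodiimide, 4-dimethylaminopyridine cat., CH2Cl2, −20 °C) to its 2-(trimethylsilyl)ethyl ester F4. Hydrostannation (Bu3SnH, Pd(PPh3)4) gives the (2E)-2-tributylstannyl enoate F5, and I2 gives the (2E)-2-iodo enoate F6 with the ester cis to the chain. Negishi coupling of F6 with (4-methylpent-3-en-1-yl)zinc bromide F7 (from 19, Zn dust, I2 cat., DMA, 80 °C; PdCl2(dppf)) comes back to the route at 35.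

Step 21. The union may suffer from protodezincation or β-hydride elimination of the alkylzinc, slow transmetalation, or geometric scrambling at the α-palladated enoate. The fallback forms the C12=C13 alkene by olefination instead of the C11–C12 bond by coupling, and sets out from iodide 37. Methyl bromoacetate and 17 (Et3N, CH2Cl2) give methyl 2-(diphenoxyphosphoryl)acetate F8, whose sodium salt (NaH, DMSO) is alkylated by 37 to the α-alkylated phosphonate F9 (epimers at the phosphonate carbon). The aldehyde partner is made by the step 2 chemistry: commercial 2-(2-bromoethyl)-1,3-dioxolane and Mg give [2-(1,3-dioxolan-2-yl)ethyl]magnesium bromide F10, which with 3, CuI and 4 gives 4-[2-(1,3-dioxolan-2-yl)ethyl]furan-2(5H)-one F11; aqueous HCl/THF unmasks 3-(5-oxo-2,5-dihydrofuran-3-yl)propanal F12. Z-selective Horner–Wadsworth–Emmons reaction of the sodium salt of F9 with F12 (NaH, THF, −78→0 °C) comes back to the route at 39.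

**Further compounds**
F1 | step 2 | [4-(trimethylsilyl)but-3-yn-1-yl]zinc bromide | C[Si](C)(C)C#CCC[Zn]Br
F2 | step 18 | tert-butyl(dimethyl){[(3R,5E)-6-methyl-3-(prop-1-en-2-yl)dec-5-en-9-yn-1-yl]oxy}silane | C#CCC/C(C)=C/C[C@@H](C(C)=C)CCO[Si](C)(C)C(C)(C)C
F3 | step 18 | (6E,9R)-11-[(tert-butyldimethylsilyl)oxy]-6-methyl-9-(prop-1-en-2-yl)undec-6-en-2-ynoic acid | OC(=O)C#CCC/C(C)=C/C[C@@H](C(C)=C)CCO[Si](C)(C)C(C)(C)C
F4 | step 18 | 2-(trimethylsilyl)ethyl (6E,9R)-11-[(tert-butyldimethylsilyl)oxy]-6-methyl-9-(prop-1-en-2-yl)undec-6-en-2-ynoate | C[Si](C)(C)CCOC(=O)C#CCC/C(C)=C/C[C@@H](C(C)=C)CCO[Si](C)(C)C(C)(C)C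
F5 | step 18 | 2-(trimethylsilyl)ethyl (2E,6E,9R)-11-[(tert-butyldimethylsilyl)oxy]-6-methyl-9-(prop-1-en-2-yl)-2-(tributylstannyl)undeca-2,6-dienoate | C[Si](C)(C)CCOC(=O)/C(=C\CC/C(C)=C/C[C@@H](C(C)=C)CCO[Si](C)(C)C(C)(C)C)[Sn](CCCC)(CCCC)CCCC
F6 | step 18 | 2-(trimethylsilyl)ethyl (2E,6E,9R)-11-[(tert-butyldimethylsilyl)oxy]-2-iodo-6-methyl-9-(prop-1-en-2-yl)undeca-2,6-dienoate | C[Si](C)(C)CCOC(=O)/C(I)=C\CC/C(C)=C/C[C@@H](C(C)=C)CCO[Si](C)(C)C(C)(C)C
F7 | step 18 | (4-methylpent-3-en-1-yl)zinc bromide | CC(C)=CCC[Zn]Br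
F8 | step 21 | methyl 2-(diphenoxyphosphoryl)acetate | COC(=O)CP(=O)(Oc1ccccc1)Oc1ccccc1
F9 | step 21 | α-alkylated phosphonate: methyl 2-(diphenoxyphosphoryl)alkanoate carrying the CH2CH2 arm of 37 on the phosphonate carbon (epimers there) | CC(C)=CCC/C(C(=O)OCC[Si](C)(C)C)=C/CC/C(C)=C/C[C@@H](C(C)=C)CCC(C(=O)OC)P(=O)(Oc1ccccc1)Oc1ccccc1
F10 | step 21 | [2-(1,3-dioxolan-2-yl)ethyl]magnesium bromide | Br[Mg]CCC1OCCO1
F11 | step 21 | 4-[2-(1,3-dioxolan-2-yl)ethyl]furan-2(5H)-one | O=C1C=C(CCC2OCCO2)CO1
F12 | step 21 | 3-(5-oxo-2,5-dihydrofuran-3-yl)propanal | O=CCCC1=CC(=O)OC1
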